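The closed, stirred vessel held a complex with two exchangeable sites, and I wanted to know where each charge of incoming ligand would stop it.

| flask | starting complex | incoming ligand | protic impurity | remark | time |
|---|---|---|---|---|---|
| Wednesday's | 10 mM | 6.6 mM | 0.50 mM | run made earlier |  |
| Sunday's | 10 mM | 45 mM | 0.50 mM | run made earlier |  |
| grey | 10 mM | 40.0 mM | 0.500 mM |  | 8.0 h |
| ochre | 10 mM | 15.0 mM | 0.500 mM |  | 8.0 h |
| teal | 10 mM | 5.00 mM | 0.500 mM |  | 8.0 h |

| run | time / h | complex with two exchanged / % | starting complex / % |
|---|---|---|---|
| Wednesday's | 1.00 | 11.6 | 54.7 |
| Wednesday's | 2.00 | 14.2 | 52.7 |
| Wednesday's | 3.00 | 13.6 | 51.0 |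
| Wednesday's | 4.00 | 14.0 | 52.6 |
| Wednesday's | 5.00 | 14.1 | 52.6 |
| Wednesday's | 6.00 | 13.2 | 52.6 |
| Sunday's | 1.00 | 94.3 | 0.1 |
| Sunday's | 2.00 | 99.6 | 0.8 |
| Sunday's | 3.00 | 100.6 | 1.0 |
| Sunday's | 4.00 | 100.4 | 0.1 |
| Sunday's | 5.00 | 100.8 | 0.3 |
| Sunday's | 6.00 | 99.4 | 0 |

(readings scatter by 0.5 percentage points)

* which of these holds the largest part of the starting complex at the end of grey (complex with one exchanged / complex with two exchanged / starting complex)
* which of these holds the largest part of the starting complex at the end of ochre (complex with one exchanged / complex with two exchanged / starting complex)
* which of these holds the largest part of the starting complex at the end of teal (complex with one exchanged / complex with two exchanged / starting complex)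
* amount of complex with two exchanged at the end of ochre, in percent of the starting complex charged

- the analysis behind the earlier runs scatters by 0.5 percentage points, standard deviation

I reckoned with 1.45 for ochre: incoming ligand charged, less protic impurity, per starting complex. I called this the usable uptake U. Wednesday's run supported it. At 5.00 h the readings left 33.3% as complex with one exchanged by difference, so the complexes had taken up 0.615 ligand each on average, by that reading, against U = 0.610 from Wednesday's charge.

Let A, B and C be the shares of starting complex, complex with one exchanged and complex with two exchanged. Once uptake has reached U, C − A = U − 1 and C = (U − B)/2.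

Sunday's first reading left 5.70% unfinished at 1.00 h, which I read as a half-life of 0.242 h. Wednesday's first reading, at 1.00 h, left 6.72% of its uptake unfinished on a smaller charge of ligand, so I carried that clock to ochre as an estimate. On that clock, I drew ochre's A falling steeply from the start and C beginning flat. The two curves would cross when uptake reached one, which I estimated near 0.408 h. The knee would come by about 1.21 h, and 8.0 h spans 33.1 half-lives, so I expected a level.

In ochre, U stands below 2, which makes incoming ligand the limiting reagent. Keeping B at Wednesday's reading, I put ochre's level at C = 55.9% and A = 10.9%. Grey, with U = 3.95, above 2, should end as complex with two exchanged. Teal, with U = 0.450, should keep A near 60.8%.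

The forecast, holding that “the impurity destroys an equal amount of ligand”, named complex with two exchanged for grey, complex with two exchanged for ochre and starting complex for teal, and gave 58.5% for ochre, above my 55.9%.

Ochre gave 58.0% of complex with two exchanged, and the largest parts were complex with two exchanged in grey, complex with two exchanged in ochre and starting complex in teal.

    protic impurity + incoming ligand → quenched reagent (k = 490 /M/min)
    complex with one exchanged + incoming ligand ⇌ leaving ligand + complex with two exchanged (K = 1.50, k = 6.20 /M/min)
    leaving ligand → by-product carried off (k = 0.0510 /min)
    starting complex + incoming ligand ⇌ leaving ligand + complex with one exchanged (K = 1.10, k = 17.0 /M/min)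

Ochre's complex with one exchanged stood at 28.9% rather than Wednesday's 33.3%, and with U = 1.45 that share returns 58.0%. A flask like ochre but charged with 17 mM of starting complex has U = 0.853, and its 33.1% of complex with one exchanged returns 26.1%. That flask held 26.1% of complex with two exchanged.

The numbers in the tables are simulated for substances that don't exist.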